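An easy step opened my reckoning: J.E closes to G with no partner, so that step keeps its own clock.

    J.E → G (k1 = 0.092 s⁻¹)
    J + E → J.E (k2 = 410 L mol⁻¹ s⁻¹)
    J + J.E → L (k3 = 190 L mol⁻¹ s⁻¹)
    J + J.E → J.J.E (k4 = 20 L mol⁻¹ s⁻¹)

| setting | maple | alder | cedar |
|---|---|---|---|
| J | 0.0010 M | 0.0010 M | 0.0010 M (fed, over 10 s) |
| E | 1.20 equiv | 1.20 equiv (fed, over 10 s) | 1.20 equiv |
| time | 25 s | 25 s | 25 s |
| remark | everything together at the start | all else is in the flask from the start; the feed brings no volume worth counting | all else is in the flask from the start; the feed brings no volume worth counting |

- the flask that comes out highest in amount of G, in percent of the J charged, or "all alike" when all lie within 1.5 percentage points (maple / alder / cedar / all alike)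
- G at the end, in percent of the J charged, maple
- G at the end, in percent of the J charged, alder
- G at the end, in percent of the J charged, cedar

- I took the time a J.E lasts with no partner, the reciprocal of 0.092 s⁻¹, which came to 10.9 s, and this turnover time, the first-order lifetime of J.E, became my tool.
- Dividing a span by it counted turnovers, and the share of J.E left unclosed over that span, with no J to take it, was exp of minus that count.
- In maple, where everything met at the start, a J.E born at once had 2.30 turnovers before the reading, so 10.0% of it stood unclosed by this count.
- In alder and cedar the feed ran for 10 s, so a J.E born at its end had 1.38 turnovers, and by the same count a quarter of it stood unclosed, more than the maple share.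
- I therefore expected alder and cedar to hold more J.E at the reading than maple.
- With E at 1.20 equiv, J was the limiting reagent, and a J.E facing c(J) at the full 0.0010 M went to L or J.J.E at 0.210 s⁻¹, faster than its closing at 0.092 s⁻¹.
- That loss depends on c(J) through the whole run, so I stopped there, with no yield of my own.
- The forecast gave G as 56% in maple, 45% in alder and 53% in cedar, and it concluded in these words: “Maple is highest”.
- The simulation gave G as 55.6% in maple, 44.9% in alder and 53.2% in cedar, so maple came out highest. J.E at the reading stood at 8.34% in maple, less than the 11.6% in alder and the 13.7% in cedar. Reading alder later, at 1.5 min, added 5.98 turnovers, which took that 11.6% of J.E down to 0.0294% by my count. That later alder flask held 0.0321% of J.E, and its G stood at 57.0%.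

(The rate constants stand for no real mixture; the flask was simulated.)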